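Skeleton numbering used throughout: ring A is C1 (quaternary, methyl), C2, C3, C4, C5; ring B is C5, C6, C7, C8, C9, C10, C1. The face of the C1 methyl group is called α, the opposite face β. TIPS = triisopropylsilyl, TES = triethylsilyl, TBS = tert-butyldimethylsilyl.

## Analysis of the target

Target 33 is a trans-fused hydroazulene of the daucane type: cyclopentane ring A (C1–C5) shares the C1–C5 bond with cycloheptene ring B, whose only alkene is the trisubstituted C8=C9 bond carrying the C8 methyl group. There are six stereocentres: quaternary C1, the secondary carbinol C2, the tertiary isopropyl carbinol C4, the ring-fusion methine C5, and the two acyloxy carbons C6 and C10. The C1 methyl and the C2 and C4 hydroxyls are α; H-5, the isopropyl group and both ester oxygens are β (1R,2R,4R,5S,6S,10R in this numbering). Both esters are angelates ((Z)-2-methylbut-2-enoates), which slip to tiglates under nucleophilic catalysis, base or prolonged heat, and the C10 ester is also allylic. Whenever C6 is a ketone it is a β,γ-unsaturated ketone (C7 lies between it and C8=C9) with an oxygen at the β-carbon C4, so conjugation of the alkene, β-elimination and epimerisation at C5 all threaten. The difficulty lies in the quaternary C1, flanked by three stereocentres, in the seven-membered ring, and in telling four oxygens apart (two identical esters, one free secondary and one free tertiary hydroxyl). The strategy rests on one observation: with C6 at the ketone level and enolised towards C5, ring B holds C5=C6 and C8=C9 separated by the C7 methylene, with C10 and C1 as the adjoining sp3 pair. That cyclohepta-1,4-diene is exactly what a cis-divinylcyclopropane gives on [3,3] rearrangement, and C8 is then the former carbene carbon, so an ester there can stand for the methyl group.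

## Retrosynthetic reasoning

33 back to 32, and 32 back to 29 and 30. The last operation only frees the C2 hydroxyl; its silyl ether is kept to the end because C2–OH is the one secondary hydroxyl that must not be acylated. Both ester C–O bonds are cut together, which asks for a triol 29 with free C6 and C10 hydroxyls; the tertiary C4 hydroxyl needs no protection because it will not acylate.

29 back to 28 and 27. The C6 and C10 oxygens are carried as the same silyl ether so that one operation frees both. The C4–isopropyl bond is cut next, giving cyclopentanone 27. The forward addition must come from the β face, and it should: the α face is closed by the C1 methyl, the C2 silyloxy group and the C5–C6 bond. The isopropyl group is brought in this late so that C4 still carries hydrogen on its β face when C5 is protonated.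

27 back to 26, 25, 24 and 23. The C6 carbinol needs hydride on the α face, the face syn to the angular methyl, so only intramolecular delivery from the α oxygen at C4 will do. A C4/C6 diketone would be an enolised 1,3-dione that no isopropyl nucleophile could use, so C6 is reduced before C4 is oxidised. A Tishchenko-type reduction of β-hydroxy ketone 23 is chosen over a borohydride-type directed reduction because it leaves C4 acylated and C6 free in 24. The two secondary hydroxyls are thereby differentiated: C6 is silylated (25), C4 is released (26) and oxidised (27).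

23 back to 21. The C6 ketone and H-5 come from the enol ether; the C5–H bond is cut. The forward protonation must be kinetic and from the β face. Base equilibration of C5 is not used because it would also pull C8=C9 into conjugation.

21 back to 19 and 18. The C8 methyl comes from the ester through the allylic alcohol. This is done while C6 is still an enol ether, so hydride reagents meet no ketone.

18 back to 11 and 16 (key step). C1–C10 and C7–C8 are cut. Cyclopropane 17 links the two: a vinylcarbene from 16 adds to the ethoxyvinyl group of 11, and the [3,3] shift then makes the quaternary centre. No other disconnection forms C1 and C10 together with their relative configuration fixed by alkene geometry.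

11 back to 10, 9, 8, 7 and 6. The C5–C6 bond is cut as a cross-coupling of alkenyl iodide 10; it is placed last because the 2-ethoxydiene is acid-labile. The C4 carbinol of 9 comes from iodoenone 8 by hydride addition anti to the C2 silyloxy group, so the single resolved centre of 6 controls C4.

6 back to 5, 4, 1 and 2. The hydroxycyclopentenone is opened by an intramolecular aldol disconnection to hydroxy diketone 3, which is the decarboxylative aldol product of 1 and 2; the racemate 4 is resolved enzymatically through acetate 5.

16 back to 14, 12 and 13. The enol ether double bond is cut by dehydration of aldol adduct 14, which comes from 12 and 13.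

## Alternatives that were turned down

Alternative 1: Ring B is closed at C1–C10 by a radical. Hydroazulenedione A1 is traced back to selenoester A2, a 3-methylcyclopentenone whose C5 carries a chain ending in a (Z)-enoyl phenylselenide. Forward, a silane-mediated radical chain generates the C10 acyl radical, which attacks the enone β-carbon C1 in a 7-endo mode; the C5 radical next to the C4 ketone then takes up hydrogen.
- For: the nucleophilic acyl radical and the electron-poor enone are polarity-matched, radicals tolerate the build-up of a quaternary centre, and the C2 silyloxy group should steer the chain to the β face. A1 arrives with the C4 ketone in place and C6 already set, so it needs neither a directed C6 reduction nor oxidation-state changes at C4. On that point it is stronger than the chosen route.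
- Against: 7-endo closure onto a fully substituted carbon is slow, so premature hydrogen transfer to the acyl radical and 6-exo attack at C5 compete. The unsaturated acyl radical is delocalised and can lose the Z geometry without which the ring cannot close. C5 is set by hydrogen transfer next to a ketone and may settle as the cis fusion. The C10 carbinol must then be made by hydride attack on the α face, syn to the adjacent angular methyl, and the C4 ketone and C10 enone must be told apart. A2 itself needs an enantioselective C6 carbinol and a Z-trisubstituted enoyl unit in a linear chain.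
- Comparison: the chosen route gives C1 and C10 in one stereospecific event with the C10 oxygen already at the alcohol level, from two short fragments.

Alternative 2: Ring B is made by one-carbon enlargement of a six-membered ring. Hydroazulenone A3 is traced back to β-hydroxy acid A4, a hydrindene whose C6 carries a hydroxyl and an acetic acid arm. Forward, anodic decarboxylation gives the C7 radical, which adds to the adjacent alkene carbon C8 and reopens with cleavage of C6–C8; the C6 hydroxyalkyl radical is then oxidised to the ketone.
- For: six–five ring systems with an angular methyl are easy to reach, no reagent is consumed, and A3 already holds the isopropyl carbinol and the C8 methyl. It is only a directed reduction, a desilylation, the acylation and a deprotection away from 33, so on steps after the key step it is clearly stronger.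
- Against: at graphite the primary radical is readily oxidised further to the cation (Hofer–Moest manifold), after which migration of C5 instead of C8, solvent capture or elimination are all open. Radical dimerisation and hydrogen abstraction compete with the 1,2-alkenyl shift. A4 needs five stereocentres and a tertiary C6 carbinol assembled linearly on the hydrindene first.
- Comparison: the chosen route instead builds ring B and two stereocentres convergently, by a step whose course is fixed by orbital symmetry, not by the balance between radical and cation.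

Alternative 3: Ring B is closed at C9–C10. Allylic alcohol A5 is traced back to iodo aldehyde A6, a fully substituted cyclopentane with the C10 aldehyde on quaternary C1 and a chain ending in a (Z)-alkenyl iodide. Forward, a Nozaki–Hiyama–Kishi reaction (divalent chromium, nickel catalysis) adds the alkenyl metal to the aldehyde.
- For: the reaction tolerates every group present and is reliable for medium rings. A5 carries all stereocentres and the C10 hydroxyl emerges free, so the endgame is the shortest of all; here it is stronger than the chosen route.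
- Against: the aldehyde is neopentyl, and the C10 configuration arises under substrate control with no clear bias. The quaternary C1, the C4 carbinol, C5, C6 and the Z-iodoalkene must each be made by separate stereocontrolled steps before cyclisation, giving a long linear precursor.
- Comparison: the chosen route creates the quaternary C1 and C10 together and draws ring A from a cyclopentenone with one resolved stereocentre.

Key step: step 11

Assumption 1 (remark on the chemistry): the lipase is taken to show its usual preference for the (R)-configured alcohol of 4-hydroxycyclopentenones; if the preference were reversed, the unreacted alcohol would be carried on instead.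

Assumption 2 (remark on the chemistry): the sense of induction of Rh2(DOSP)4 (dirhodium tetrakis[N-(4-dodecylphenylsulfonyl)prolinate]) is taken over from its cyclopropanations of styrenes and vinyl ethers with vinyldiazoacetates, which calls for the S catalyst here; if the sense were opposite, the R catalyst would be used.

## Route

Step 1
Reactants: 1 methylglyoxal; 2 lithium acetoacetate
Product: 4 rac-4-hydroxy-3-methylcyclopent-2-en-1-one, via 3-hydroxyhexane-2,5-dione 3 (not isolated)
Conditions: H2O, NaHCO3 (pH 7–8), rt; then aq. NaOH (pH 11–12), rt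
Reagents that add atoms: none
Why: Decarboxylative aldol addition of the acetoacetate methylene to the aldehyde of 1 gives 3, whose methyl ketone enolate closes onto the more electrophilic α-hydroxy ketone carbonyl (intramolecular aldol condensation) in dilute base; this is the classical cyclopentenolone synthesis and gives the racemate.

Step 2
Reactants: 4 rac-4-hydroxy-3-methylcyclopent-2-en-1-one
Product: 5 (1R)-2-methyl-4-oxocyclopent-2-en-1-yl acetate
Conditions: lipase PS (Burkholderia cepacia), vinyl acetate, t-BuOMe, 30 °C, stopped a little before half conversion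
Reagents that add atoms: vinyl acetate, CC(=O)OC=C
Why: Lipase-catalysed kinetic resolution by irreversible transesterification; the (R)-alcohol should be acylated faster, and the unreacted (S)-enantiomer of 4 is removed by chromatography.

Step 3
Reactants: 5 (1R)-2-methyl-4-oxocyclopent-2-en-1-yl acetate
Product: 6 (4R)-4-hydroxy-3-methylcyclopent-2-en-1-one
Conditions: lipase PS, KH2PO4/K2HPO4 buffer (pH 7), acetone, rt
Reagents that add atoms: none
Why: Enzymatic hydrolysis at neutral pH frees the alcohol without the elimination that carbonate or hydroxide would cause in a 4-acyloxycyclopentenone, and the second pass through the same (R)-selective enzyme should raise the enantiomeric purity.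

Step 4
Reactants: 6 (4R)-4-hydroxy-3-methylcyclopent-2-en-1-one
Product: 7 (4R)-3-methyl-4-(triisopropylsilyloxy)cyclopent-2-en-1-one
Conditions: i-Pr3SiOTf, 2,6-lutidine, CH2Cl2, −78 °C
Reagents that add atoms: triisopropylsilyl triflate, CC(C)[Si](OS(=O)(=O)C(F)(F)F)(C(C)C)C(C)C
Why: Silylation of a secondary alcohol with a silyl triflate and a hindered pyridine base, fast enough at low temperature to spare the base-sensitive hydroxy enone; the bulky ether later shields the α face and lasts to the final step.

Step 5
Reactants: 7 (4R)-3-methyl-4-(triisopropylsilyloxy)cyclopent-2-en-1-one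
Product: 8 (4R)-2-iodo-3-methyl-4-(triisopropylsilyloxy)cyclopent-2-en-1-one
Conditions: I2, pyridine–CH2Cl2 (1:1), 0 °C → rt, extended time
Reagents that add atoms: iodine, II
Why: α-Iodination of the enone by conjugate addition of pyridine, iodination of the enolate and elimination; the β-methyl group slows the addition, but the reaction type is established for 3-methylcycloalkenones.

Step 6
Reactants: 8 (4R)-2-iodo-3-methyl-4-(triisopropylsilyloxy)cyclopent-2-en-1-one
Product: 9 (1S,4R)-2-iodo-3-methyl-4-(triisopropylsilyloxy)cyclopent-2-en-1-ol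
Conditions: NaBH4, CeCl3·7H2O, MeOH, −78 → −40 °C
Reagents that add atoms: none
Why: Luche reduction gives clean 1,2-reduction of the iodoenone; hydride attacks anti to the silyloxy group, so the new hydroxyl (the future C4 oxygen) is cis to it (1S).

Step 7
Reactants: 9 (1S,4R)-2-iodo-3-methyl-4-(triisopropylsilyloxy)cyclopent-2-en-1-ol
Product: 10 triethyl{[(1S,4R)-2-iodo-3-methyl-4-(triisopropylsilyloxy)cyclopent-2-en-1-yl]oxy}silane
Conditions: Et3SiCl, imidazole, CH2Cl2, 0 °C
Reagents that add atoms: chlorotriethylsilane, CC[Si](Cl)(CC)CC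
Why: Standard silylation; the triethylsilyl ether is chosen because it must later be cleaved in the presence of TBS and TIPS ethers.

Step 8
Reactants: 10 triethyl{[(1S,4R)-2-iodo-3-methyl-4-(triisopropylsilyloxy)cyclopent-2-en-1-yl]oxy}silane
Product: 11 {[(1S,4R)-2-(1-ethoxyethenyl)-3-methyl-4-(triisopropylsilyloxy)cyclopent-2-en-1-yl]oxy}triethylsilane
Conditions: Pd(PPh3)4 (5 mol %), CuI (20 mol %), CsF, DMF, 45 °C; chromatography on Et3N-washed silica
Reagents that add atoms: tributyl(1-ethoxyvinyl)stannane, CCCC[Sn](CCCC)(CCCC)C(=C)OCC
Why: Stille coupling of the alkenyl iodide, with CuI and fluoride to speed transmetalation at the hindered tetrasubstituted alkene; the acid-labile 2-ethoxydiene is made last so that it meets no protic or Lewis-acidic step before the key reaction.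

Step 9
Reactants: 12 ethyl diazoacetate; 13 (tert-butyldimethylsilyloxy)acetaldehyde
Product: 14 ethyl 4-(tert-butyldimethylsilyloxy)-2-diazo-3-hydroxybutanoate (racemic)
Conditions: DBU (0.2 equiv), MeCN, rt
Reagents that add atoms: none
Why: Amine-catalysed aldol-type addition of the diazoacetate carbon to the aldehyde; the carbinol centre is of no consequence because it is eliminated in the next step.

Step 10
Reactants: 14 ethyl 4-(tert-butyldimethylsilyloxy)-2-diazo-3-hydroxybutanoate
Product: 16 ethyl (E)-4-(tert-butyldimethylsilyloxy)-2-diazobut-3-enoate, via dichlorophosphate ester 15 (not isolated)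
Conditions: POCl3, Et3N, CH2Cl2, 0 °C; used at once, kept cold
Reagents that add atoms: none
Why: Dehydration of β-hydroxy-α-diazo esters through the dichlorophosphate is the standard entry to vinyldiazoacetates; elimination can only go towards C4 and anti elimination should favour the E silyl enol ether.

Step 11
Reactants: 11 {[(1S,4R)-2-(1-ethoxyethenyl)-3-methyl-4-(triisopropylsilyloxy)cyclopent-2-en-1-yl]oxy}triethylsilane; 16 ethyl (E)-4-(tert-butyldimethylsilyloxy)-2-diazobut-3-enoate
Product: 18 bicyclic cycloheptadiene ester (6-ethoxy and 8-ethoxycarbonyl on the C5=C6/C8=C9 diene; 1α-methyl; 2α-OTIPS; 4α-OTES; 10β-OTBS), via cis-divinylcyclopropane 17 (not isolated)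
Conditions: Rh2(S-DOSP)4 (1 mol %), hexanes, −40 °C → rt, 16 added over 2 h; then toluene, 110 °C
Reagents that add atoms: none
Why: The catalyst turns 16 into a rhodium-bound donor/acceptor vinylcarbene that cyclopropanates only the terminal, electron-rich C6=C7 enol ether bond of 11 (forming C7–C8 and the temporary C6–C8 bond); the tetrasubstituted ring alkene and the hindered C–H bonds next to the silyloxy groups should not compete, and the hydrocarbon solvent and the E substituent on the vinyl terminus disfavour attack at the vinylogous carbon. In 17 the cyclopentenyl and siloxyvinyl groups are cis (alkenyl cis to the carbene's donor group), and any trans isomer can reach that arrangement on heating because the C6–C8 bond of this donor–acceptor cyclopropane opens reversibly. Ring B then closes by a [3,3] sigmatropic shift through the boat transition state with both alkenes folded over the three-membered ring: C10 bonds to C1, C6–C8 breaks, and the alkenes reappear at C8=C9 and C5=C6. The closest known reaction type is the tandem cyclopropanation–Cope rearrangement of rhodium vinylcarbenes with dienes, a formal (4+3) cycloaddition. The seven-membered ring is thus closed by a concerted, strain-releasing 3,3-shift and not by an end-to-end cyclisation. C10 is controlled by the E geometry of the silyl enol ether, which puts the silyloxy group outward in the boat and hence trans to the C1 methyl. C1 is controlled by the C6/C8 configuration of 17, set by the S catalyst, which brings C10 onto the β face, anti to the α silyloxy groups at C2 and C4, so catalyst and substrate are matched. The C1 methyl points inward in the boat and raises the barrier, which is why the rearrangement is finished at 110 °C.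

Step 12
Reactants: 18 bicyclic cycloheptadiene ester
Product: 19 allylic alcohol (8-hydroxymethyl; otherwise as 18)
Conditions: i-Bu2AlH (3 equiv), CH2Cl2, −78 °C; aq. KNaC4H4O6 work-up
Reagents that add atoms: none
Why: 1,2-Reduction of the conjugated ester to the allylic alcohol; the enol ether and the three silyl ethers are inert, and doing this before the C6 ketone is unveiled avoids any chemoselectivity problem.

Step 13
Reactants: 19 allylic alcohol
Product: 21 8-methyl enol ether (6-ethoxy-C5=C6/C8=C9 diene with 1α,8-dimethyl; silyl ethers as in 18), via allylic mesylate 20 (not isolated)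
Conditions: MsCl, Et3N, THF, −40 °C; then LiEt3BH, −40 → 0 °C
Reagents that add atoms: none
Why: The primary allylic alcohol is activated as its mesylate and displaced by hydride at the unhindered primary carbon (SN2), a standard deoxygenation that leaves the C8=C9 alkene where it is.

Step 14
Reactants: 21 8-methyl enol ether
Product: 23 β-hydroxy ketone (6-oxo; 4α-hydroxy; 5β-H; 2α-OTIPS; 10β-OTBS), via 4-O-triethylsilyl ketone 22 (not isolated)
Conditions: AcOH–THF–H2O (3:1:1), 0 °C → rt
Reagents that add atoms: water, O
Why: Weak aqueous acid hydrolyses the enol ether in the way 1-alkoxycyclohexa-1,4-dienes are hydrolysed to β,γ-unsaturated ketones without conjugation, and then cleaves the TES ether while the TBS and TIPS ethers stay. C5 is protonated on the β face because the α face is flanked by the C1 methyl and the C4 silyloxy group, which gives the trans ring fusion.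

Step 15
Reactants: 23 β-hydroxy ketone
Product: 24 4α-isobutyryloxy-6β-ol
Conditions: SmI2 (0.3 equiv), i-PrCHO (6 equiv), THF, −10 °C
Reagents that add atoms: 2-methylpropanal, CC(C)C=O
Why: Evans–Tishchenko reduction: the samarium-bound hemiacetal formed from the C4 hydroxyl and the aldehyde delivers hydride intramolecularly to the α face of the C6 ketone, giving the 1,3-anti diol with the 6β-hydroxyl (6S) free and the C4 oxygen acylated, so the two secondary hydroxyls are differentiated in the same step.

Step 16
Reactants: 24 4α-isobutyryloxy-6β-ol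
Product: 25 6β,10β-bis(tert-butyldimethylsilyloxy) 4α-isobutyrate
Conditions: t-BuMe2SiOTf, 2,6-lutidine, CH2Cl2, −78 → 0 °C
Reagents that add atoms: tert-butyldimethylsilyl triflate, CC(C)(C)[Si](C)(C)OS(=O)(=O)C(F)(F)F
Why: Silylation of the free C6 hydroxyl; C6 now carries the same group as C10 so that both can be released together later.

Step 17
Reactants: 25 6β,10β-bis(tert-butyldimethylsilyloxy) 4α-isobutyrate
Product: 26 4α-ol (6β,10β-bis-OTBS; 2α-OTIPS)
Conditions: i-Bu2AlH (3 equiv), CH2Cl2, −78 °C; aq. KNaC4H4O6 work-up
Reagents that add atoms: none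
Why: Reductive cleavage of the ester frees the C4 hydroxyl; silyl ethers and the isolated alkene are untouched.

Step 18
Reactants: 26 4α-ol
Product: 27 4-ketone (5β-H; 6β,10β-bis-OTBS; 2α-OTIPS)
Conditions: Dess–Martin periodinane, NaHCO3, CH2Cl2, 0 °C → rt
Reagents that add atoms: none
Why: Dess–Martin oxidation under buffered, non-basic conditions gives the cyclopentanone without epimerising C5 or eliminating the β-silyloxy group at C6.

Step 19
Reactants: 27 4-ketone
Product: 28 4α-hydroxy-4β-isopropyl compound (6β,10β-bis-OTBS; 2α-OTIPS)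
Conditions: i-PrMgCl, CeCl3 (dried), THF, −78 → −40 °C
Reagents that add atoms: isopropylmagnesium chloride, CC(C)[Mg]Cl
Why: The organocerium reagent adds to the hindered, enolisable ketone without enolisation or β-hydride reduction; it attacks the β face because the α face is closed by the C1 methyl, the C2 silyloxy group and the C5–C6 bond, which gives the 4α-hydroxyl and 4β-isopropyl group (4R).

Step 20
Reactants: 28 4α-hydroxy-4β-isopropyl compound
Product: 29 4α,6β,10β-triol 2α-TIPS ether
Conditions: HF·pyridine, pyridine, THF, 0 °C → rt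
Reagents that add atoms: none
Why: Buffered HF·pyridine cleaves the two secondary TBS ethers; the TIPS ether is intrinsically slower and sits on the crowded α face next to the quaternary carbon, and the buffered fluoride medium avoids ionising the allylic C10 oxygen.

Step 21
Reactants: 29 4α,6β,10β-triol 2α-TIPS ether; 30 angelic acid
Product: 32 6β,10β-bis-angelate 2α-TIPS ether, via mixed anhydride 31 (not isolated)
Conditions: 30 (6 equiv), 2,4,6-Cl3C6H2COCl, Et3N, toluene, rt; then 29, 80 °C
Reagents that add atoms: none
Why: Yamaguchi-type esterification through the mixed anhydride without a nucleophilic pyridine catalyst, the conditions under which angelates form with least Z-to-E isomerisation; the two secondary hydroxyls react and the tertiary C4 hydroxyl does not.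

Step 22
Reactants: 32 6β,10β-bis-angelate 2α-TIPS ether
Product: 33 target, (1R,3R,3aR,4R,8S,8aS)-1,3-dihydroxy-3a,6-dimethyl-1-(propan-2-yl)-1,2,3,3a,4,7,8,8a-octahydroazulene-4,8-diyl bis[(2Z)-2-methylbut-2-enoate]
Conditions: HF·pyridine, THF, rt → 40 °C
Reagents that add atoms: none
Why: Fluoride cleavage of the last silyl ether under weakly acidic conditions, which neither hydrolyse nor isomerise the angelates; the C2 and C10 oxygens are anti across C1, so no acyl migration is expected.

## Compound list

1 | methylglyoxal | CC(=O)C=O | starting material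
2 | lithium acetoacetate | [Li+].CC(=O)CC([O-])=O | starting material
3 | 3-hydroxyhexane-2,5-dione (racemic) | CC(=O)CC(O)C(C)=O | intermediate (not isolated)
4 | rac-4-hydroxy-3-methylcyclopent-2-en-1-one | CC1=CC(=O)CC1O | intermediate
5 | (1R)-2-methyl-4-oxocyclopent-2-en-1-yl acetate | O=C1C=C(C)[C@H](OC(C)=O)C1 | intermediate
6 | (4R)-4-hydroxy-3-methylcyclopent-2-en-1-one | O=C1C=C(C)[C@H](O)C1 | intermediate
7 | (4R)-3-methyl-4-(triisopropylsilyloxy)cyclopent-2-en-1-one | O=C1C=C(C)[C@H](O[Si](C(C)C)(C(C)C)C(C)C)C1 | intermediate
8 | (4R)-2-iodo-3-methyl-4-(triisopropylsilyloxy)cyclopent-2-en-1-one | O=C1C(I)=C(C)[C@H](O[Si](C(C)C)(C(C)C)C(C)C)C1 | intermediate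
9 | (1S,4R)-2-iodo-3-methyl-4-(triisopropylsilyloxy)cyclopent-2-en-1-ol (cis) | IC1=C(C)[C@H](O[Si](C(C)C)(C(C)C)C(C)C)C[C@@H]1O | intermediate
10 | triethyl{[(1S,4R)-2-iodo-3-methyl-4-(triisopropylsilyloxy)cyclopent-2-en-1-yl]oxy}silane | IC1=C(C)[C@H](O[Si](C(C)C)(C(C)C)C(C)C)C[C@@H]1O[Si](CC)(CC)CC | intermediate
11 | {[(1S,4R)-2-(1-ethoxyethenyl)-3-methyl-4-(triisopropylsilyloxy)cyclopent-2-en-1-yl]oxy}triethylsilane (key-step diene) | C=C(OCC)C1=C(C)[C@H](O[Si](C(C)C)(C(C)C)C(C)C)C[C@@H]1O[Si](CC)(CC)CC | intermediate
12 | ethyl diazoacetate | CCOC(=O)C=[N+]=[N-] | starting material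
13 | (tert-butyldimethylsilyloxy)acetaldehyde | CC(C)(C)[Si](C)(C)OCC=O | starting material
14 | ethyl 4-(tert-butyldimethylsilyloxy)-2-diazo-3-hydroxybutanoate (racemic) | CCOC(=O)C(=[N+]=[N-])C(O)CO[Si](C)(C)C(C)(C)C | intermediate
15 | ethyl 4-(tert-butyldimethylsilyloxy)-3-(dichlorophosphoryloxy)-2-diazobutanoate | CCOC(=O)C(=[N+]=[N-])C(OP(=O)(Cl)Cl)CO[Si](C)(C)C(C)(C)C | intermediate (not isolated)
16 | ethyl (E)-4-(tert-butyldimethylsilyloxy)-2-diazobut-3-enoate | CCOC(=O)C(=[N+]=[N-])/C=C/O[Si](C)(C)C(C)(C)C | intermediate
17 | ethyl (1S,2R)-2-ethoxy-1-[(E)-2-(tert-butyldimethylsilyloxy)ethenyl]-2-[(3R,5S)-2-methyl-5-(triethylsilyloxy)-3-(triisopropylsilyloxy)cyclopent-1-en-1-yl]cyclopropane-1-carboxylate (alkenyl groups cis) | CCOC(=O)[C@]1(/C=C/O[Si](C)(C)C(C)(C)C)C[C@@]1(OCC)C2=C(C)[C@H](O[Si](C(C)C)(C(C)C)C(C)C)C[C@@H]2O[Si](CC)(CC)CC | intermediate (not isolated)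
18 | bicyclic cycloheptadiene ester: hydroazulene with C5=C6 (6-OEt) and C8=C9 (8-CO2Et), 1α-methyl, 2α-OTIPS, 4α-OTES, 10β-OTBS | CCOC=1CC(C(=O)OCC)=C[C@@H](O[Si](C)(C)C(C)(C)C)[C@@]2(C)[C@H](O[Si](C(C)C)(C(C)C)C(C)C)C[C@H](O[Si](CC)(CC)CC)C=12 | intermediate
19 | allylic alcohol: as 18 with 8-CH2OH | CCOC=1CC(CO)=C[C@@H](O[Si](C)(C)C(C)(C)C)[C@@]2(C)[C@H](O[Si](C(C)C)(C(C)C)C(C)C)C[C@H](O[Si](CC)(CC)CC)C=12 | intermediate
20 | allylic mesylate: as 18 with 8-CH2OSO2CH3 | CCOC=1CC(COS(C)(=O)=O)=C[C@@H](O[Si](C)(C)C(C)(C)C)[C@@]2(C)[C@H](O[Si](C(C)C)(C(C)C)C(C)C)C[C@H](O[Si](CC)(CC)CC)C=12 | intermediate (not isolated)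
21 | 8-methyl enol ether: as 18 with 8-CH3 | CCOC=1CC(C)=C[C@@H](O[Si](C)(C)C(C)(C)C)[C@@]2(C)[C@H](O[Si](C(C)C)(C(C)C)C(C)C)C[C@H](O[Si](CC)(CC)CC)C=12 | intermediate
22 | 6-ketone with 4α-OTES, 5β-H, 2α-OTIPS, 10β-OTBS, C8=C9 | O=C1CC(C)=C[C@@H](O[Si](C)(C)C(C)(C)C)[C@@]2(C)[C@H](O[Si](C(C)C)(C(C)C)C(C)C)C[C@H](O[Si](CC)(CC)CC)[C@H]12 | intermediate (not isolated)
23 | β-hydroxy ketone: 6-oxo, 4α-OH, 5β-H, 2α-OTIPS, 10β-OTBS | O=C1CC(C)=C[C@@H](O[Si](C)(C)C(C)(C)C)[C@@]2(C)[C@H](O[Si](C(C)C)(C(C)C)C(C)C)C[C@H](O)[C@H]12 | intermediate
24 | 4α-isobutyryloxy-6β-ol (2α-OTIPS, 10β-OTBS) | O[C@H]1CC(C)=C[C@@H](O[Si](C)(C)C(C)(C)C)[C@@]2(C)[C@H](O[Si](C(C)C)(C(C)C)C(C)C)C[C@H](OC(=O)C(C)C)[C@H]12 | intermediate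
25 | 6β,10β-bis-OTBS 4α-isobutyrate (2α-OTIPS) | CC(C)(C)[Si](C)(C)O[C@H]1CC(C)=C[C@@H](O[Si](C)(C)C(C)(C)C)[C@@]2(C)[C@H](O[Si](C(C)C)(C(C)C)C(C)C)C[C@H](OC(=O)C(C)C)[C@H]12 | intermediate
26 | 4α-ol (6β,10β-bis-OTBS, 2α-OTIPS) | CC(C)(C)[Si](C)(C)O[C@H]1CC(C)=C[C@@H](O[Si](C)(C)C(C)(C)C)[C@@]2(C)[C@H](O[Si](C(C)C)(C(C)C)C(C)C)C[C@H](O)[C@H]12 | intermediate
27 | 4-ketone (5β-H, 6β,10β-bis-OTBS, 2α-OTIPS) | CC(C)(C)[Si](C)(C)O[C@H]1CC(C)=C[C@@H](O[Si](C)(C)C(C)(C)C)[C@@]2(C)[C@H](O[Si](C(C)C)(C(C)C)C(C)C)CC(=O)[C@H]12 | intermediate
28 | 4α-hydroxy-4β-isopropyl compound (6β,10β-bis-OTBS, 2α-OTIPS) | CC(C)(C)[Si](C)(C)O[C@H]1CC(C)=C[C@@H](O[Si](C)(C)C(C)(C)C)[C@@]2(C)[C@H](O[Si](C(C)C)(C(C)C)C(C)C)C[C@@](O)(C(C)C)[C@H]12 | intermediate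
29 | 4α,6β,10β-triol 2α-TIPS ether | O[C@H]1CC(C)=C[C@@H](O)[C@@]2(C)[C@H](O[Si](C(C)C)(C(C)C)C(C)C)C[C@@](O)(C(C)C)[C@H]12 | intermediate
30 | angelic acid, (Z)-2-methylbut-2-enoic acid | C/C=C(/C)C(=O)O | starting material
31 | (Z)-2-methylbut-2-enoic 2,4,6-trichlorobenzoic anhydride | C/C=C(/C)C(=O)OC(=O)c1c(Cl)cc(Cl)cc1Cl | intermediate (not isolated)
32 | 6β,10β-bis-angelate 2α-TIPS ether | C/C=C(/C)C(=O)O[C@H]1CC(C)=C[C@@H](OC(=O)/C(C)=C\C)[C@@]2(C)[C@H](O[Si](C(C)C)(C(C)C)C(C)C)C[C@@](O)(C(C)C)[C@H]12 | intermediate
33 | CNP0249167.2, (1R,3R,3aR,4R,8S,8aS)-1,3-dihydroxy-3a,6-dimethyl-1-(propan-2-yl)-1,2,3,3a,4,7,8,8a-octahydroazulene-4,8-diyl bis[(2Z)-2-methylbut-2-enoate] | C/C=C(/C)C(=O)O[C@H]1CC(C)=C[C@@H](OC(=O)/C(C)=C\C)[C@@]2(C)[C@H](O)C[C@@](O)(C(C)C)[C@H]12 | target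

## Step count and least certain steps

Total: 22 steps. Longest linear sequence: 20 steps (steps 1–8 and 11–22); the diazo ester branch (steps 9 and 10) joins at step 11.

Step 11 (key step). Most likely to go wrong: the donor–acceptor cyclopropane opens to a zwitterion that closes to a five-membered ring or transfers a proton before the slow [3,3] shift, which is retarded by the inward methyl on the fully substituted C1; loss of 16 to a pyrazole adds to this. Fallback: set out from 10 and drop the ethoxy group, so that the cyclopropane has no donor and can only rearrange.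
- Stille coupling of 10 with a vinyl tin reagent should give triethyl{[(1S,4R)-2-ethenyl-3-methyl-4-(triisopropylsilyloxy)cyclopent-2-en-1-yl]oxy}silane F1, a plain 1,3-diene of the classical substrate class.
- The same rhodium-catalysed tandem reaction with 16 should give the 6-unsubstituted cycloheptadiene ester F2.
- Hydroboration–oxidation (BH3·SMe2; then NaBO3) of the electron-rich C5=C6 alkene from the β face, in the presence of the deactivated enoate, should give the 5β-H 6β-hydroxy ester F3 by one syn addition.
- Silylation should give the 6β-silyloxy ester F4, i-Bu2AlH the allylic alcohol F5, and mesylation with LiEt3BH the 8-methyl tris-silyl ether F6.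
- Selective methanolysis of the TES ether (pyridinium tosylate, MeOH) returns to 26.

Step 10. Most likely to go wrong: decomposition of the electron-rich vinyl diazo ester during the dehydration (electrocyclisation to a pyrazole, desilylation by chloride) or formation of an E/Z mixture.

Step 14. Most likely to go wrong: epimerisation at C5 towards the cis-fused ketone, or migration of the C8=C9 alkene into conjugation, while the free β,γ-unsaturated ketone sits in acid for the time the TES cleavage needs. Fallback: set out from 21 and never expose an enolisable C6 ketone until C4 is quaternary.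
- Pyridinium tosylate and ethylene glycol should trap the oxocarbenium ion formed by β-face protonation as the 6,6-ethylenedioxy 4α-alcohol F7, with loss of the TES ether.
- Dess–Martin oxidation should give the keto ketal F8, and i-PrMgCl/CeCl3 the 4α-hydroxy-4β-isopropyl ketal F9.
- Mild aqueous acid should release the tertiary β-hydroxy ketone F10 (the same compound as A3).
- Evans–Saksena reduction (Me4NBH(OAc)3, AcOH–MeCN, −30 °C), directed by the tertiary C4 hydroxyl, should give the 6β-ol F11.
- HF·pyridine then cleaves the C10 TBS ether and returns to 29.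

Step 19. Most likely to go wrong: enolisation of the ketone (with epimerisation at C5 or β-elimination of the C6 silyloxy group) or β-hydride reduction, because the branched nucleophile is slow at this hindered carbonyl. Fallback: set out from 27 with a smaller sp2 nucleophile that has no β-hydrogen to transfer. Isopropenylmagnesium bromide with CeCl3 should give the 4β-isopropenyl carbinol F12. Hydrogenation with RhCl(PPh3)3 and H2, selective for the 1,1-disubstituted alkene over the ring alkene, returns to 28.

Step 21. Most likely to go wrong: Z-to-E isomerisation of the acyl group to the tiglate during the long heating that the neopentyl C10 hydroxyl needs, or incomplete acylation there. Fallback: set out from 29 and build the Z alkene on the ester after acylation. Carbodiimide coupling with 2-[bis(2,2,2-trifluoroethoxy)phosphoryl]propanoic acid should give the 6,10-bis(phosphonopropanoate) F13. Still–Gennari olefination with acetaldehyde (KN(SiMe3)2, 18-crown-6, THF, −78 °C) then forms both (Z)-2-methylbut-2-enoates and returns to 32.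

## Further compounds

F1 | step 11 | triethyl{[(1S,4R)-2-ethenyl-3-methyl-4-(triisopropylsilyloxy)cyclopent-2-en-1-yl]oxy}silane | C=CC1=C(C)[C@H](O[Si](C(C)C)(C(C)C)C(C)C)C[C@@H]1O[Si](CC)(CC)CC
F2 | step 11 | 6-unsubstituted cycloheptadiene ester (C5=C6–H, 8-CO2Et on C8=C9, 1α-methyl, 2α-OTIPS, 4α-OTES, 10β-OTBS) | CCOC(=O)C1=C[C@@H](O[Si](C)(C)C(C)(C)C)[C@@]2(C)[C@H](O[Si](C(C)C)(C(C)C)C(C)C)C[C@H](O[Si](CC)(CC)CC)C2=CC1
F3 | step 11 | 5β-H 6β-hydroxy ester (8-CO2Et, 4α-OTES, 2α-OTIPS, 10β-OTBS) | O[C@H]1CC(C(=O)OCC)=C[C@@H](O[Si](C)(C)C(C)(C)C)[C@@]2(C)[C@H](O[Si](C(C)C)(C(C)C)C(C)C)C[C@H](O[Si](CC)(CC)CC)[C@H]12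
F4 | step 11 | 6β-(tert-butyldimethylsilyloxy) ester | CC(C)(C)[Si](C)(C)O[C@H]1CC(C(=O)OCC)=C[C@@H](O[Si](C)(C)C(C)(C)C)[C@@]2(C)[C@H](O[Si](C(C)C)(C(C)C)C(C)C)C[C@H](O[Si](CC)(CC)CC)[C@H]12
F5 | step 11 | 8-hydroxymethyl compound (6β,10β-bis-OTBS, 4α-OTES, 2α-OTIPS) | CC(C)(C)[Si](C)(C)O[C@H]1CC(CO)=C[C@@H](O[Si](C)(C)C(C)(C)C)[C@@]2(C)[C@H](O[Si](C(C)C)(C(C)C)C(C)C)C[C@H](O[Si](CC)(CC)CC)[C@H]12
F6 | step 11 | 8-methyl tris-silyl ether (6β,10β-bis-OTBS, 4α-OTES, 2α-OTIPS) | CC(C)(C)[Si](C)(C)O[C@H]1CC(C)=C[C@@H](O[Si](C)(C)C(C)(C)C)[C@@]2(C)[C@H](O[Si](C(C)C)(C(C)C)C(C)C)C[C@H](O[Si](CC)(CC)CC)[C@H]12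
F7 | step 14 | 6,6-ethylenedioxy 4α-alcohol (5β-H, 2α-OTIPS, 10β-OTBS) | O1CCOC12CC(C)=C[C@@H](O[Si](C)(C)C(C)(C)C)[C@@]3(C)[C@H](O[Si](C(C)C)(C(C)C)C(C)C)C[C@H](O)[C@H]23
F8 | step 14 | 6,6-ethylenedioxy 4-ketone | O1CCOC12CC(C)=C[C@@H](O[Si](C)(C)C(C)(C)C)[C@@]3(C)[C@H](O[Si](C(C)C)(C(C)C)C(C)C)CC(=O)[C@H]23
F9 | step 14 | 6,6-ethylenedioxy 4α-hydroxy-4β-isopropyl compound | O1CCOC12CC(C)=C[C@@H](O[Si](C)(C)C(C)(C)C)[C@@]3(C)[C@H](O[Si](C(C)C)(C(C)C)C(C)C)C[C@@](O)(C(C)C)[C@H]23
F10 | step 14 | 6-ketone with 4α-hydroxy-4β-isopropyl, 2α-OTIPS, 10β-OTBS | O=C1CC(C)=C[C@@H](O[Si](C)(C)C(C)(C)C)[C@@]2(C)[C@H](O[Si](C(C)C)(C(C)C)C(C)C)C[C@@](O)(C(C)C)[C@H]12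
F11 | step 14 | 4α,6β-diol with 10β-OTBS and 2α-OTIPS | O[C@H]1CC(C)=C[C@@H](O[Si](C)(C)C(C)(C)C)[C@@]2(C)[C@H](O[Si](C(C)C)(C(C)C)C(C)C)C[C@@](O)(C(C)C)[C@H]12
F12 | step 19 | 4α-hydroxy-4β-isopropenyl compound (6β,10β-bis-OTBS, 2α-OTIPS) | CC(C)(C)[Si](C)(C)O[C@H]1CC(C)=C[C@@H](O[Si](C)(C)C(C)(C)C)[C@@]2(C)[C@H](O[Si](C(C)C)(C(C)C)C(C)C)C[C@@](O)(C(C)=C)[C@H]12
F13 | step 21 | 6β,10β-bis{2-[bis(2,2,2-trifluoroethoxy)phosphoryl]propanoate} of 29 (epimers at the phosphonate carbons) | CC(C(=O)O[C@H]1CC(C)=C[C@@H](OC(=O)C(C)P(=O)(OCC(F)(F)F)OCC(F)(F)F)[C@@]2(C)[C@H](O[Si](C(C)C)(C(C)C)C(C)C)C[C@@](O)(C(C)C)[C@H]12)P(=O)(OCC(F)(F)F)OCC(F)(F)F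
A1 | alternative 1 | hydroazulene-4,10-dione (6β-OTBS, 2α-OTES, C8=C9 enone) | CC(C)(C)[Si](C)(C)O[C@H]1CC(C)=CC(=O)[C@@]2(C)[C@H](O[Si](CC)(CC)CC)CC(=O)[C@H]12
A2 | alternative 1 | Se-phenyl (Z)-selenoester of the C5 side chain on the 3-methylcyclopentenone | O=C([Se]c1ccccc1)/C=C(C)\C[C@H](O[Si](C)(C)C(C)(C)C)C2=C(C)[C@H](O[Si](CC)(CC)CC)CC2=O
A3 | alternative 2 | hydroazulenone with C6 ketone (4α-hydroxy-4β-isopropyl, 2α-OTIPS, 10β-OTBS) | O=C1CC(C)=C[C@@H](O[Si](C)(C)C(C)(C)C)[C@@]2(C)[C@H](O[Si](C(C)C)(C(C)C)C(C)C)C[C@@](O)(C(C)C)[C@H]12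
A4 | alternative 2 | hydrindene β-hydroxy acid (C6 carbinol carrying the acetic acid arm; either C6 epimer, that centre is lost) | OC(=O)CC1(O)C(C)=C[C@@H](O[Si](C)(C)C(C)(C)C)[C@@]2(C)[C@H](O[Si](C(C)C)(C(C)C)C(C)C)C[C@@](O)(C(C)C)[C@H]12
A5 | alternative 3 | hydroazulene with free C10 hydroxyl (6β-OTBS, 4α-OTES, 2α-OTIPS) | CC(C)(C)[Si](C)(C)O[C@H]1CC(C)=C[C@@H](O)[C@@]2(C)[C@H](O[Si](C(C)C)(C(C)C)C(C)C)C[C@@](O[Si](CC)(CC)CC)(C(C)C)[C@H]12
A6 | alternative 3 | cyclopentane carbaldehyde with (Z)-alkenyl iodide side chain | O=C[C@@]1(C)[C@H](O[Si](C(C)C)(C(C)C)C(C)C)C[C@@](O[Si](CC)(CC)CC)(C(C)C)[C@@H]1[C@@H](O[Si](C)(C)C(C)(C)C)C/C(C)=C\I
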